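**Retrosynthetic overview**
- Last bond: C7–C8 of the nonenyl chain (alkenyl CH to the CH(CH3) on ring B). It is made by a nickel-catalysed enantioconvergent radical cross-electrophile coupling of a racemic α-chloroethyl pyranone (fragment 1, ring B) with an (E)-alkenyl bromide carrying ring A (fragment 2); this step also sets C8.
- Fragment 1: the hydroxypentyl arm comes from the same kind of radical coupling (α-chloroethyl pyranone + propanoyl chloride), then Felkin reduction; the second chloride is installed by lateral enolate chlorination.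
- Fragment 2: the C2–C3 bond comes from a vinylogous aldol of the lateral pyranone lithium enolate with an anti α-methyl-β-silyloxy aldehyde, made by Brown anti-crotylation of (E)-3-bromo-2-methylpropenal and ozonolysis.
- Rings: one ring-forming event only. 2,6-Diethyl-3,5-dimethyl-4-pyranone is built first (pentan-3-one + propanoic acid, triketone cyclodehydration) and used twice, first as ring B, then as ring A; no ring is closed later.

Assumption: the sense of induction of the two nickel/bis(oxazoline) couplings is carried over from 1-arylethyl chlorides and is confirmed on the racemic monochloride before use; both ligand antipodes are commercial.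

**Step 1**
Reactants: 1 pentan-3-one; 2 propanoic acid (2 equiv)
Product: 4 2,6-diethyl-3,5-dimethyl-4H-pyran-4-one, via triketone 3 (not isolated)
Conditions: PPA, 95 °C, 6 h
Reagents that add atoms: none
Why: Double C-acylation of the ketone by propanoic acid in polyphosphoric acid gives triketone 3, whose cyclodehydration (classical 4-pyranone synthesis) closes the fully substituted ring, with no stereocentre remaining.

**Step 2**
Reactants: 4 2,6-diethyl-3,5-dimethyl-4H-pyran-4-one
Product: 6 rac-2-(1-chloroethyl)-6-ethyl-3,5-dimethyl-4H-pyran-4-one, via sodium dienolate 5 (not isolated)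
Conditions: NaN(SiMe3)2 (1.05 equiv), THF, −78 °C, 30 min; cannulate into C2Cl6 (1.5 equiv), THF, −78 °C
Reagents that add atoms: hexachloroethane ClC(Cl)(Cl)C(Cl)(Cl)Cl
Why: Lateral (vinylogous) deprotonation of one ethyl group by the sodium amide gives extended sodium enolate 5, the more reactive counter-ion for halogen transfer, which takes chlorine from C2Cl6 at its γ-carbon (enolate halogenation), inverse addition limiting over-chlorination; the new centre is deliberately racemic.

**Step 3**
Reactants: 6 rac-2-(1-chloroethyl)-6-ethyl-3,5-dimethyl-4H-pyran-4-one (1.5 equiv); 7 propanoyl chloride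
Product: 8 2-ethyl-3,5-dimethyl-6-[(2R)-3-oxopentan-2-yl]-4H-pyran-4-one
Conditions: NiCl2(dme) (10 mol %), 2,2'-(propane-2,2-diyl)bis(4-phenyl-4,5-dihydrooxazole) (Ph-BOX, 22 mol %, antipode per assumption), Mn powder (3 equiv), 2,6-dimethylbenzoic acid (0.75 equiv), DMA/THF 3:7, 3 Å MS, 20 °C
Reagents that add atoms: none
Why: Proposed new method: the nickel-catalysed enantioconvergent reductive acyl cross-electrophile coupling known for 1-arylethyl chlorides is extended to the pyranone analogue, whose C–Cl bond is cleaved to a planar, pyranone-stabilised (vinylogous α-keto) radical that is captured by the chiral bis(oxazoline) propanoyl-nickel species, so that reductive elimination gives the (R) centre from either enantiomer of 6.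

**Step 4**
Reactants: 8 2-ethyl-3,5-dimethyl-6-[(2R)-3-oxopentan-2-yl]-4H-pyran-4-one
Product: 9 2-ethyl-6-[(2S,3S)-3-hydroxypentan-2-yl]-3,5-dimethyl-4H-pyran-4-one
Conditions: LiBH(s-Bu)3 (1.2 equiv), THF, −78 °C, 1 h; H2O
Reagents that add atoms: none
Why: Felkin–Anh reduction with a bulky non-chelating hydride (pyranone as the perpendicular large group, hydride passing the α-hydrogen) gives the anti (2S,3S) alcohol and locks the labile α-centre before it can epimerise.

**Step 5**
Reactants: 9 2-ethyl-6-[(2S,3S)-3-hydroxypentan-2-yl]-3,5-dimethyl-4H-pyran-4-one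
Product: 11 2-[(1RS)-1-chloroethyl]-6-[(2S,3S)-3-hydroxypentan-2-yl]-3,5-dimethyl-4H-pyran-4-one, via dilithio dianion 10 (not isolated)
Conditions: LiN(SiMe3)2 (2.2 equiv), THF, −78 °C, 45 min; cannulate into C2Cl6 (1.5 equiv), THF, −78 °C; H2O
Reagents that add atoms: hexachloroethane ClC(Cl)(Cl)C(Cl)(Cl)Cl
Why: The alkoxide shields its own branched arm, so the second equivalent of base removes the unhindered CH2 of the remaining ethyl group and the extended enolate is chlorinated by C2Cl6 (vinylogous enolate chlorination), lithium being kept as counter-ion here so that the vinylogous aldolate does not fragment by retro-aldol; the epimer mixture at CHCl is irrelevant because this carbon becomes a radical in step 11.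

**Step 6**
Reactants: 12 2-methylprop-2-enal
Product: 14 (2E)-3-bromo-2-methylprop-2-enal, via dibromide 13 (not isolated)
Conditions: Br2 (1.0 equiv), CH2Cl2, −78 to 0 °C; Et3N (1.2 equiv), 0 °C to rt
Reagents that add atoms: bromine BrBr
Why: Alkene bromination followed by E2 dehydrobromination through the more acidic CH2Br hydrogen gives the conjugated 3-bromo enal, the (E) isomer (Br trans to the formyl group) being the thermodynamically favoured one.

**Step 7**
Reactants: 14 (2E)-3-bromo-2-methylprop-2-enal; 15 (E)-but-2-ene (2 equiv)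
Product: 17 (1E,3R,4R)-1-bromo-2,4-dimethylhexa-1,5-dien-3-ol, via crotylborane 16 (not isolated)
Conditions: 15, KOt-Bu, n-BuLi, THF, −78 to −45 °C; (+)-Ipc2BOMe, −78 °C; BF3·OEt2, −78 °C; 14, −78 °C, 4 h; 3 M NaOH, 30% H2O2, rt
Reagents that add atoms: none
Why: Brown asymmetric crotylboration: the (E)-crotylborane reacts through a chair Zimmerman–Traxler transition state (E gives anti) and the isopinocampheyl groups of the (+)-series direct attack to the Re face of the aldehyde, setting the anti (3R,4R) pair.

**Step 8**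
Reactants: 17 (1E,3R,4R)-1-bromo-2,4-dimethylhexa-1,5-dien-3-ol
Product: 18 {[(1E,3R,4R)-1-bromo-2,4-dimethylhexa-1,5-dien-3-yl]oxy}triethylsilane
Conditions: Et3SiOTf (1.2 equiv), 2,6-lutidine, CH2Cl2, −78 °C
Reagents that add atoms: triethylsilyl trifluoromethanesulfonate CC[Si](CC)(CC)OS(=O)(=O)C(F)(F)F
Why: Silyl ether formation with a silyl triflate and hindered base installs a non-chelating, acid-labile triethylsilyl group that later enforces open-chain Felkin control.

**Step 9**
Reactants: 18 {[(1E,3R,4R)-1-bromo-2,4-dimethylhexa-1,5-dien-3-yl]oxy}triethylsilane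
Product: 20 (2S,3R,4E)-5-bromo-2,4-dimethyl-3-[(triethylsilyl)oxy]pent-4-enal, via ozonide 19 (not isolated)
Conditions: O3, CH2Cl2, −78 °C (Sudan red 7B end point); PPh3, −78 °C to rt
Reagents that add atoms: ozone [O-][O+]=O
Why: Ozonolysis with reductive work-up cleaves the electron-richer monosubstituted alkene selectively over the bromine-deactivated trisubstituted one and leaves both stereocentres untouched.

**Step 10**
Reactants: 4 2,6-diethyl-3,5-dimethyl-4H-pyran-4-one (2.0 equiv); 20 (2S,3R,4E)-5-bromo-2,4-dimethyl-3-[(triethylsilyl)oxy]pent-4-enal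
Product: 23 2-[(2R,3R,4R,5R,6E)-7-bromo-3,5-dihydroxy-4,6-dimethylhept-6-en-2-yl]-6-ethyl-3,5-dimethyl-4H-pyran-4-one, via lithium dienolate 21 (not isolated), via lithium aldolate 22 (not isolated)
Conditions: 4, LiN(SiMe3)2 (1.9 equiv), THF, −78 °C, 30 min; 20, −78 °C, 1 h; 1 M HCl, THF, 0 °C to rt, 1 h
Reagents that add atoms: none
Why: Vinylogous lithium aldol addition of the lateral pyranone enolate, in which Felkin–Anh attack reinforced by the 1,3-anti preference of the anti α-methyl-β-silyloxy aldehyde sets C3 (syn to the C4 methyl, anti to the C5 oxygen), the open antiperiplanar transition state of the (Z)-ethylidene enolate is expected to give the 2,3-anti relationship (the least secure stereocentre of the route, minor isomer separated), lithium holds the aldolate against retro-aldol, and the acidic quench removes the triethylsilyl group.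

**Step 11**
Reactants: 11 2-[(1RS)-1-chloroethyl]-6-[(2S,3S)-3-hydroxypentan-2-yl]-3,5-dimethyl-4H-pyran-4-one (1.3 equiv); 23 2-[(2R,3R,4R,5R,6E)-7-bromo-3,5-dihydroxy-4,6-dimethylhept-6-en-2-yl]-6-ethyl-3,5-dimethyl-4H-pyran-4-one
Product: 24 2-ethyl-6-[(2R,3R,4R,5R,6E,8R)-3,5-dihydroxy-8-{6-[(2S,3S)-3-hydroxypentan-2-yl]-3,5-dimethyl-4-oxo-4H-pyran-2-yl}-4,6-dimethylnon-6-en-2-yl]-3,5-dimethyl-4H-pyran-4-one
Conditions: NiCl2(dme) (10 mol %), cyclopropane-1,1-diyl-bridged bis(indano-oxazoline) ligand (11 mol %, antipode per assumption), Mn powder (3 equiv), NaI (0.5 equiv), DMA, 0 °C, 24 h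
Reagents that add atoms: none
Why: Proposed new method: the nickel-catalysed enantioconvergent reductive cross-electrophile coupling of 1-arylethyl chlorides with disubstituted alkenyl bromides is extended to a pyranone chloride and a trisubstituted alkenyl bromide bearing free hydroxyls, the alkenyl bromide adding oxidatively to low-valent nickel with retention of the (E) geometry, halogen abstraction from either epimer of 11 giving a planar pyranone-stabilised radical, and its capture and reductive elimination at the chiral bis(oxazoline) nickel centre forming the C7–C8 bond and setting (8R) under catalyst control, remote from all other stereocentres.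

**Compound list**
1 | pentan-3-one | CCC(=O)CC | starting material
2 | propanoic acid | CCC(=O)O | starting material
3 | 4,6-dimethylnonane-3,5,7-trione (stereoisomer mixture) | CCC(=O)C(C)C(=O)C(C)C(=O)CC | intermediate (not isolated)
4 | 2,6-diethyl-3,5-dimethyl-4H-pyran-4-one | CCc1oc(CC)c(C)c(=O)c1C | intermediate
5 | sodium (2Z)-6-ethyl-2-ethylidene-3,5-dimethyl-2H-pyran-4-olate (Z geometry assumed) | C/C=C1\OC(CC)=C(C)C(O[Na])=C1C | intermediate (not isolated)
6 | rac-2-(1-chloroethyl)-6-ethyl-3,5-dimethyl-4H-pyran-4-one | CCc1oc(C(C)Cl)c(C)c(=O)c1C | intermediate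
7 | propanoyl chloride | CCC(=O)Cl | starting material
8 | 2-ethyl-3,5-dimethyl-6-[(2R)-3-oxopentan-2-yl]-4H-pyran-4-one | CCc1oc([C@@H](C)C(=O)CC)c(C)c(=O)c1C | intermediate
9 | 2-ethyl-6-[(2S,3S)-3-hydroxypentan-2-yl]-3,5-dimethyl-4H-pyran-4-one | CCc1oc([C@@H](C)[C@@H](O)CC)c(C)c(=O)c1C | intermediate
10 | dilithium (2Z)-2-ethylidene-3,5-dimethyl-6-[(2S,3S)-3-oxidopentan-2-yl]-2H-pyran-4-olate | C/C=C1\OC([C@@H](C)[C@@H](O[Li])CC)=C(C)C(O[Li])=C1C | intermediate (not isolated)
11 | 2-[(1RS)-1-chloroethyl]-6-[(2S,3S)-3-hydroxypentan-2-yl]-3,5-dimethyl-4H-pyran-4-one | CC(Cl)c1oc([C@@H](C)[C@@H](O)CC)c(C)c(=O)c1C | intermediate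
12 | 2-methylprop-2-enal | CC(=C)C=O | starting material
13 | rac-2,3-dibromo-2-methylpropanal | O=CC(C)(Br)CBr | intermediate (not isolated)
14 | (2E)-3-bromo-2-methylprop-2-enal | O=C/C(C)=C/Br | intermediate
15 | (E)-but-2-ene | C/C=C/C | starting material
16 | [(2E)-but-2-en-1-yl]bis(isopinocampheyl)borane, (+)-Ipc2BOMe series | C/C=C/CB([C@H]1C[C@H]2C[C@@H]([C@@H]1C)C2(C)C)[C@H]1C[C@H]2C[C@@H]([C@@H]1C)C2(C)C | intermediate (not isolated)
17 | (1E,3R,4R)-1-bromo-2,4-dimethylhexa-1,5-dien-3-ol | C=C[C@@H](C)[C@@H](O)/C(C)=C/Br | intermediate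
18 | {[(1E,3R,4R)-1-bromo-2,4-dimethylhexa-1,5-dien-3-yl]oxy}triethylsilane | C=C[C@@H](C)[C@@H](O[Si](CC)(CC)CC)/C(C)=C/Br | intermediate
19 | 3-{(2S,3R,4E)-5-bromo-4-methyl-3-[(triethylsilyl)oxy]pent-4-en-2-yl}-1,2,4-trioxolane (mixture at the ring carbon) | O1COC(O1)[C@@H](C)[C@@H](O[Si](CC)(CC)CC)/C(C)=C/Br | intermediate (not isolated)
20 | (2S,3R,4E)-5-bromo-2,4-dimethyl-3-[(triethylsilyl)oxy]pent-4-enal | O=C[C@@H](C)[C@@H](O[Si](CC)(CC)CC)/C(C)=C/Br | intermediate
21 | lithium (2Z)-6-ethyl-2-ethylidene-3,5-dimethyl-2H-pyran-4-olate (Z geometry assumed) | C/C=C1\OC(CC)=C(C)C(O[Li])=C1C | intermediate (not isolated)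
22 | lithium (2R,3R,4R,5R,6E)-7-bromo-2-(6-ethyl-3,5-dimethyl-4-oxo-4H-pyran-2-yl)-4,6-dimethyl-5-[(triethylsilyl)oxy]hept-6-en-3-olate | CCc1oc([C@H](C)[C@H](O[Li])[C@@H](C)[C@@H](O[Si](CC)(CC)CC)/C(C)=C/Br)c(C)c(=O)c1C | intermediate (not isolated)
23 | 2-[(2R,3R,4R,5R,6E)-7-bromo-3,5-dihydroxy-4,6-dimethylhept-6-en-2-yl]-6-ethyl-3,5-dimethyl-4H-pyran-4-one | CCc1oc([C@H](C)[C@H](O)[C@@H](C)[C@@H](O)/C(C)=C/Br)c(C)c(=O)c1C | intermediate
24 | 2-ethyl-6-[(2R,3R,4R,5R,6E,8R)-3,5-dihydroxy-8-{6-[(2S,3S)-3-hydroxypentan-2-yl]-3,5-dimethyl-4-oxo-4H-pyran-2-yl}-4,6-dimethylnon-6-en-2-yl]-3,5-dimethyl-4H-pyran-4-one | CCc1oc([C@H](C)[C@H](O)[C@@H](C)[C@@H](O)/C(C)=C/[C@@H](C)c2oc([C@@H](C)[C@@H](O)CC)c(C)c(=O)c2C)c(C)c(=O)c1C | target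

**Totals**
Total step count: 11. Longest linear sequence: 6 steps (1, 2, 3, 4, 5, 11; the branch 6, 7, 8, 9, 10, 11 is equally long).

**Three steps most likely to fail**

Step 11 (key coupling). The pyranone-stabilised radical, the trisubstituted alkenyl bromide and three free hydroxyls are all outside the tested scope; homocoupling of 11 or its reduction back to 9 could dominate. The fallback sets out from 23 and keeps 11 as the partner. Palladium-catalysed Miyaura borylation of 23 (PdCl2(PPh3)2, PPh3, KOPh, B2pin2, toluene, 50 °C) gives 2-ethyl-6-[(2R,3R,4R,5R,6E)-3,5-dihydroxy-4,6-dimethyl-7-(4,4,5,5-tetramethyl-1,3,2-dioxaborolan-2-yl)hept-6-en-2-yl]-3,5-dimethyl-4H-pyran-4-one F1. F1 is then joined to 11 by a copper-catalysed enantioconvergent radical C(sp3)–C(sp2) coupling (CuI, chiral cinchona-derived anionic N,N,P ligand, LiOt-Bu, catalytic NaI). Here the same pyranone radical is generated by single-electron transfer and captured at a chiral alkenyl-copper centre, so the nucleophile is preformed and no metal reductant is needed. The fallback comes back to the route at 24.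

Step 10 (vinylogous aldol). The 2,3-anti selectivity of the lithium enolate is the least secure stereochemical call, and 20 can epimerise or eliminate under basic conditions. The fallback sets out from 4. Deprotonation with LiN(SiMe3)2 gives lithium dienolate 21, which is trapped with Me3SiCl and the product isolated as {[(2Z)-6-ethyl-2-ethylidene-3,5-dimethyl-2H-pyran-4-yl]oxy}trimethylsilane F2. F2 is added to 20 in a BF3·OEt2-promoted vinylogous Mukaiyama aldol (CH2Cl2, −78 °C). This is non-basic and goes through an open transition state, which is anti-selective at the γ-carbon and Felkin/1,3-anti at the aldehyde. The product is 2-{(2R,3R,4R,5R,6E)-7-bromo-3-hydroxy-4,6-dimethyl-5-[(triethylsilyl)oxy]hept-6-en-2-yl}-6-ethyl-3,5-dimethyl-4H-pyran-4-one F3, and 1 M HCl in THF removes the silyl group. The fallback comes back to the route at 23.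

Step 3 (acyl coupling). The pyranone chloride may be reduced directly by Mn, and ketone 8 is a vinylogous 1,3-dicarbonyl compound whose α-centre can racemise. The fallback sets out from 4 and turns that lability into an advantage. Lithium dienolate 21, made from 4 with LiN(SiMe3)2, is C-acylated with N-methoxy-N-methylpropanamide (THF, −78 °C) to give rac-2-ethyl-3,5-dimethyl-6-(3-oxopentan-2-yl)-4H-pyran-4-one F4. F4 is reduced under dynamic kinetic resolution with an anti-(2S,3S)-selective ketoreductase (NADP+, glucose, glucose dehydrogenase, pH 7 buffer, 30 °C), the α-centre equilibrating through the enol while only one enantiomer is reduced. The fallback comes back to the route at 9.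

**Further compounds**
F1 | step 11 | 2-ethyl-6-[(2R,3R,4R,5R,6E)-3,5-dihydroxy-4,6-dimethyl-7-(4,4,5,5-tetramethyl-1,3,2-dioxaborolan-2-yl)hept-6-en-2-yl]-3,5-dimethyl-4H-pyran-4-one | CCc1oc([C@H](C)[C@H](O)[C@@H](C)[C@@H](O)/C(C)=C/B2OC(C)(C)C(C)(C)O2)c(C)c(=O)c1C
F2 | step 10 | {[(2Z)-6-ethyl-2-ethylidene-3,5-dimethyl-2H-pyran-4-yl]oxy}trimethylsilane | C/C=C1\OC(CC)=C(C)C(O[Si](C)(C)C)=C1C
F3 | step 10 | 2-{(2R,3R,4R,5R,6E)-7-bromo-3-hydroxy-4,6-dimethyl-5-[(triethylsilyl)oxy]hept-6-en-2-yl}-6-ethyl-3,5-dimethyl-4H-pyran-4-one | CCc1oc([C@H](C)[C@H](O)[C@@H](C)[C@@H](O[Si](CC)(CC)CC)/C(C)=C/Br)c(C)c(=O)c1C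
F4 | step 3 | rac-2-ethyl-3,5-dimethyl-6-(3-oxopentan-2-yl)-4H-pyran-4-one | CCc1oc(C(C)C(=O)CC)c(C)c(=O)c1C
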